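## The problem

Compound 22 (CNP0351377.0) is a linear chain of seven benzene rings, lettered A to G along the chain, joined by six diaryl ether oxygens and carrying seventeen free phenolic hydroxyls. It has no stereocentre, so no centre can or must control another; the whole difficulty is regiochemical. Rings B, D and F are one and the same unit, a 1,4-dioxygenated ring with hydroxyls at C3 and C5: its C1 oxygen lies between two ring hydrogens (open), its C4 oxygen between two hydroxyls (crowded), and the open oxygen always points toward ring A. Rings C and E carry their two ether oxygens on the neighbouring carbons C1 and C6, ring C with hydroxyls at C3, C4 and C5 and ring E at C3 and C5; the ends are a 2,4,6-trihydroxyphenyl (ring A) and a 3,4,5-trihydroxyphenyl (ring G) ether. Six C–O bonds therefore have to be placed between electron-rich rings, most of them beside one or two ortho oxygens, and a positional isomer would be very hard to separate from the right compound. The free polyphenol is sensitive to air and base, so all hydroxyls must travel as ethers that survive base, copper and peracid, and be released only in the last step. The enabling feature is that ring A has its C4 hydroxyl para to its only ether carbon C1, and ring G likewise: such a hydroxyl can enter as a formyl group, which activates a fluoride on the ether carbon for displacement by a phenoxide and is afterwards exchanged for oxygen by a peracid. The same para (rings B, D, F) or ortho (rings C, E) relation holds between the two ether oxygens of every inner ring, so the device can serve the whole chain.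

## Retrosynthesis

**22 to 21.** The fifteen O–CH3 bonds of heptamer diol 21 are cut last, by Lewis-acid ether cleavage. Methyl ethers are preferred to benzyl ethers because the purchasable ring precursors already carry them, because they add the least bulk beside the carbons that must be substituted, and because diaryl ethers offer the Lewis acid no sp3 carbon. The forward step must cleave every methyl ether, including those flanked by aryloxy groups, with air excluded.

**21 to 19.** The C4–O bonds of rings A and G are traced back to C4–CHO bonds in heptamer dialdehyde 19, by peracid oxidation with aryl migration through bis(formate) 20. No other retron converts the activating group of an aromatic substitution into oxygen in one operation. Both rings have oxygen donors ortho or para to the formyl group, as the migration requires.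

**19 to 17, 12 and 13 (the central disconnection).** The C1(ring A)–O and O–C1(ring G) bonds are cut, leaving pentamer diol 17 and the two fluoroaldehydes 12 and 13. Cutting an inner ether instead would halve the molecule more evenly, but rings B to F have no position where an activating group could later become a needed substituent; only the end rings do. The precursor loses two rings and keeps no protecting group. The forward reaction must tell the open ring B phenol from the crowded ring F phenol. Steric matching does this: 12 has its fluoride between two methoxy groups and 13 has an open fluoride, so each coupling has exactly one crowded partner. The mono-capped hexamer 18 is passed through without isolation.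

**17 to 15, then to 11, 12 and 13.** The two phenols of 17 come from the formyl groups of pentamer dialdehyde 15 through bis(formate) 16. Then 15 is cut at the B–C and E–F ethers in the same two-ended way, through tetramer 14, to trimer diol 11. Ring B has the substitution pattern of ring A and ring F that of ring G, so 12 and 13 are used a second time, and the trimer stage rehearses the end-capping on cheaper material. The alternative, growing the chain ring by ring from one end, would need a protecting group on the far terminus and one coupling plus one oxidation per ring. Growth from the middle lets every oxidation unmask two phenols, which are exactly the two needed next.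

**11 to 9, then to 7 and 8.** The ring C and ring E phenols of 11 come from trimer dialdehyde 9 through bis(formate) 10. Ring E has its two ether oxygens ortho to each other, so it is cut at the D–E ether into phenol 7 and the ortho-fluoroaldehyde 8. The crowded ring D phenoxide meets a fluoride with a single ortho neighbour, and both methoxy groups of 8 are meta to the carbon attacked.

**7 to 6, then to 4 and 5.** Ring C is cut at the C–D ether. Here the halide must sit between the formyl group and a methoxy group. The corresponding fluoride is not an article of commerce, so bromide 5 and copper catalysis are used; the ortho-carbonyl group and the open phenol 4 make this the most favourable Ullmann pairing in the molecule. The two oxygens of ring D are told apart by a methoxymethyl group on the crowded one in 6. It is removed by dilute acid, which leaves the formyl group of 7 untouched; a benzyl ether would have to be hydrogenolysed beside an aldehyde.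

**4 to 2, then to 1.** Phenol 4 is reached from syringaldehyde 1 by the same formyl-to-hydroxyl exchange (through 2 and formate 3). Ring D thus also enters as an aldehyde, and all seven rings derive from five purchasable benzaldehydes.

## Roads not taken

**Alternative 1: ring A by twofold Claisen condensation.** Ring A would be cut twice, each time between a hydroxyl carbon next to the ether carbon and its CH neighbour. In the forward sense the aryloxymalonate A2 (aryl = protected ring B) and the ketodiester A3 would be condensed with methoxide in two Claisen acylations to give the phloroglucinol diester A1.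

- Merits: the phloroglucinol oxygen pattern arises automatically, the reagents are cheap, and the crowded A–B ether is made at an sp3 carbon before ring A exists, with no aromatic substitution.
- Weak points: A2 has an acidic C–H between its esters, and once deprotonated its ester groups acylate poorly, while A3 condenses with itself. A1 then needs saponification, double decarboxylation and methylation of three hydroxyls. Above all, the effort buys one terminal ring; debenzylation and five more aryl ethers remain.
- Comparison: for the A–B bond alone this road is at least as safe as the chosen one. The chosen plan sets against it the small fluoride leaving group, the pairing with the open ring B phenoxide, and the fact that ring A costs no step of its own, since it arrives in the same flask as ring G and is unmasked together with it.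

**Alternative 2: ring C by cyclobutenone ring expansion.** Ring C would be cut between its CH carbon and the adjacent hydroxyl carbon. The squarate A6 would be converted into the racemic 4-hydroxy-4-(1-aryloxyvinyl)cyclobutenone A5, which on heating in xylene should open to a dienylketene and electrocyclise to the A–B–C trimer hydroquinone A4.

- Merits: ring C is the only ring with five contiguous oxygens, and here it would form with all five in place and with regiochemistry fixed by connectivity. The crowded B–C ether is made as a vinyl ether. This is better than the chosen plan at ring C, which needs its single copper-catalysed coupling (step 3) at a doubly flanked bromide.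
- Weak points: A5 requires addition of an alpha-metalated aryl vinyl ether, whose generation competes with ring metalation of two electron-rich arenes. A4 is an easily oxidised hydroquinone whose two hydroxyls must be differentiated, one for arylation by ring D and one for methylation. The sequence is linear from ring A and leaves rings D to G and three ethers open.
- Comparison: the chosen plan sets against it a ring C bought as bromide 5, the ortho-formyl assistance in the coupling, and the avoidance of any free hydroquinone.

**Alternative 3: ring G by Danheiser benzannulation.** Ring G would be cut at C1–C2 and C5–C6 (C1 the ether carbon). Heating the racemic cyclobutenone A9 with the ethynyl ether A8 of protected ring F in toluene should give the phenol A7 through a vinylketene, a [2+2] adduct and a dienylketene.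

- Merits: the annulation is regiospecific and convergent, and the crowded F–G oxygen is bonded before ring G exists, so the crowded phenoxide need not be arylated. It also needs no formyl-to-hydroxyl oxidation on ring G.
- Weak points: A8, the ethynyl ether of a doubly ortho-substituted phenol, is laborious and labile, and A9 is not a stock compound. The ring built is one that can be bought as 13.
- Comparison: the chosen plan sets against it a one-flask attachment of ring G to an open fluoride, with the oxidation shared with ring A in one step.

Key step: step 9

## Route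

Assumption: aldehydes 5 and 8 are treated as purchasable; should a catalogue fail, each is one standard electrophilic substitution (ring bromination, Vilsmeier formylation) away from a commodity arene.

Step 1
Reactants: 1 4-hydroxy-3,5-dimethoxybenzaldehyde (syringaldehyde)
Product: 2 3,5-dimethoxy-4-(methoxymethoxy)benzaldehyde
Conditions: MOMCl, K2CO3, DMF, 0 °C to rt
Reagents that add atoms: chloromethyl methyl ether (MOMCl), COCCl
Why: Williamson-type O-alkylation of the phenoxide; the resulting acetal resists base, copper and buffered peracid and later leaves under dilute acid that an aldehyde tolerates.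

Step 2
Reactants: 2 3,5-dimethoxy-4-(methoxymethoxy)benzaldehyde
Product: 4 3,5-dimethoxy-4-(methoxymethoxy)phenol, via aryl formate 3 (not isolated)
Conditions: mCPBA, CH2Cl2, 0 °C to rt; aq. NaHCO3 wash; then K2CO3 (cat.), MeOH, rt
Reagents that add atoms: mCPBA (3-chloroperbenzoic acid), OOC(=O)c1cccc(Cl)c1
Why: Baeyer–Villiger oxidation with aryl migration (Dakin-type outcome), favoured by the trialkoxyaryl group, followed by base-catalysed transesterification of formate 3 to methyl formate.

Step 3
Reactants: 4 3,5-dimethoxy-4-(methoxymethoxy)phenol; 5 2-bromo-3,4,5-trimethoxybenzaldehyde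
Product: 6 2-[3,5-dimethoxy-4-(methoxymethoxy)phenoxy]-3,4,5-trimethoxybenzaldehyde
Conditions: CuI (10 mol %), picolinic acid (20 mol %), K3PO4, DMSO, 90 °C, Ar
Reagents that add atoms: none
Why: Copper-catalysed Ullmann diaryl ether coupling; the ortho-formyl group assists insertion of copper into the C–Br bond, phenol 4 has no ortho substituent, and 2-bromo-3,4,5-trialkoxybenzoyl compounds are classical partners in this coupling.

Step 4
Reactants: 6 2-[3,5-dimethoxy-4-(methoxymethoxy)phenoxy]-3,4,5-trimethoxybenzaldehyde
Product: 7 2-(4-hydroxy-3,5-dimethoxyphenoxy)-3,4,5-trimethoxybenzaldehyde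
Conditions: 3 M aq. HCl, THF, 50 °C
Reagents that add atoms: none
Why: Acid hydrolysis of the methoxymethyl acetal; the diaryl ether, the methyl ethers and the formyl group are inert to dilute aqueous acid.

Step 5
Reactants: 7 2-(4-hydroxy-3,5-dimethoxyphenoxy)-3,4,5-trimethoxybenzaldehyde; 8 2-fluoro-4,6-dimethoxybenzaldehyde
Product: 9 2-[4-(2-formyl-3,5-dimethoxyphenoxy)-3,5-dimethoxyphenoxy]-3,4,5-trimethoxybenzaldehyde (C–D–E trimer dialdehyde)
Conditions: Cs2CO3, degassed DMSO, 100 °C, Ar
Reagents that add atoms: none
Why: Nucleophilic aromatic substitution (SNAr) through a Meisenheimer adduct stabilised by the ortho-formyl group; the crowded ring D phenoxide meets a fluoride with one ortho neighbour, and both methoxy groups of 8 are meta to the carbon attacked.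

Step 6
Reactants: 9 C–D–E trimer dialdehyde
Product: 11 2-[4-(2-hydroxy-3,5-dimethoxyphenoxy)-3,5-dimethoxyphenoxy]-3,4,5-trimethoxyphenol (C–D–E trimer diol), via trimer bis(formate) 10 (not isolated)
Conditions: mCPBA (2.4 equiv), CH2Cl2, 0 °C to rt; aq. NaHCO3 wash; then K2CO3 (cat.), MeOH, rt, Ar
Reagents that add atoms: mCPBA (3-chloroperbenzoic acid), OOC(=O)c1cccc(Cl)c1
Why: Twofold Baeyer–Villiger oxidation; each formyl group sits on a ring with ortho and para oxygen donors, so aryl migration should win over hydride migration, and the phenols are released only after the peracid is gone, which guards the electron-rich rings against over-oxidation.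

Step 7
Reactants: 11 C–D–E trimer diol; 12 4-fluoro-3,5-dimethoxybenzaldehyde; 13 4-fluoro-2,6-dimethoxybenzaldehyde
Product: 15 B–C–D–E–F pentamer dialdehyde (4-formyl-2,6-dimethoxyphenyl on the ring C oxygen, 4-formyl-3,5-dimethoxyphenyl on the ring E oxygen), via tetramer aldehyde phenol 14 (not isolated)
Conditions: 12 (1.05 equiv), Cs2CO3 (1.1 equiv), degassed DMSO, 90 °C, Ar; then 13 (1.5 equiv), Cs2CO3 (1.5 equiv), 110 °C
Reagents that add atoms: none
Why: Two consecutive SNAr reactions sorted by crowding: fluoride 12, flanked by two methoxy groups, should be taken by the ring C phenoxide (one ortho neighbour) and not by the ring E phenoxide (two ortho oxygens), which then takes the open fluoride 13; the step rehearses the end-capping of step 9.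

Step 8
Reactants: 15 B–C–D–E–F pentamer dialdehyde
Product: 17 B–C–D–E–F pentamer diol (open ring B hydroxyl and crowded ring F hydroxyl free, eleven methyl ethers), via pentamer bis(formate) 16 (not isolated)
Conditions: mCPBA (2.4 equiv), CH2Cl2, 0 °C to rt; aq. NaHCO3 wash; then K2CO3 (cat.), MeOH, rt, Ar
Reagents that add atoms: mCPBA (3-chloroperbenzoic acid), OOC(=O)c1cccc(Cl)c1
Why: Twofold Baeyer–Villiger oxidation; the ring B aldehyde has a para aryloxy group and the ring F aldehyde two ortho methoxy groups and a para aryloxy group, so both aryl groups migrate, and methanolysis frees exactly the two phenols the end-capping needs.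

Step 9
Reactants: 17 B–C–D–E–F pentamer diol; 12 4-fluoro-3,5-dimethoxybenzaldehyde; 13 4-fluoro-2,6-dimethoxybenzaldehyde
Product: 19 A–G heptamer dialdehyde (4-formyl-2,6-dimethoxyphenyl on the ring B oxygen, 4-formyl-3,5-dimethoxyphenyl on the ring F oxygen, fifteen methyl ethers), via hexamer aldehyde phenol 18 (not isolated)
Conditions: 12 (1.1 equiv), Cs2CO3 (1.0 equiv), degassed DMSO, 90 °C, Ar, until the ring B phenol is consumed; then 13 (1.5 equiv), Cs2CO3 (1.5 equiv), 110 °C
Reagents that add atoms: none
Why: Each ether forms by addition of a caesium phenoxide to the fluorine-bearing carbon para to the formyl group, giving a Meisenheimer adduct whose charge is taken up by the aldehyde, and by loss of fluoride; the closest known reaction type is the SNAr diaryl ether synthesis from phenols and 4-fluorobenzaldehydes. No ring is closed and no stereocentre is formed. The step needs site selectivity between the two phenols of 17, and crowding supplies it: fluoride 12 lies between two methoxy groups and can be reached by the ring B phenoxide, which has two ortho hydrogens, whereas attack by the ring F phenoxide would have to build an ether with four ortho substituents. Stage one is therefore run with 12 alone and one equivalent of base until the ring B phenol is gone, the ring F phenoxide of 18 standing by. Fluoride 13, whose ortho positions are free, is then charged with more base and should be taken by the only phenoxide left. Each coupling thus joins one crowded and one open partner. Both formyl groups end up para to the new ether oxygens, on the carbons where rings A and G need their hydroxyls. The same sorting will have been tested in step 7 on a cheaper diol.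

Step 10
Reactants: 19 A–G heptamer dialdehyde
Product: 21 A–G heptamer diol (C4 hydroxyls of rings A and G free, fifteen methyl ethers), via heptamer bis(formate) 20 (not isolated)
Conditions: mCPBA (2.4 equiv), CH2Cl2, 0 °C to rt; aq. NaHCO3 wash; then K2CO3 (cat.), MeOH, rt, Ar
Reagents that add atoms: mCPBA (3-chloroperbenzoic acid), OOC(=O)c1cccc(Cl)c1
Why: Twofold Baeyer–Villiger oxidation of the same two aldehyde types as in step 8, then formate methanolysis; the formates keep the new phenols masked while peracid is present.

Step 11
Reactants: 21 A–G heptamer diol
Product: 22 CNP0351377.0 (heptamer A–G with all seventeen hydroxyls free)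
Conditions: BBr3 (about 2 equiv per OMe), CH2Cl2, −78 °C to rt, Ar; then H2O, 0 °C; reversed-phase purification under Ar
Reagents that add atoms: none
Why: Lewis-acid cleavage of aryl methyl ethers by BBr3, in which bromide attacks the methyl carbon of the boron–oxygen adduct; the diaryl ether C–O bonds offer no sp3 carbon and should survive.

## Compound list

1 | 4-hydroxy-3,5-dimethoxybenzaldehyde (syringaldehyde) | COc1cc(C=O)cc(OC)c1O | starting material
2 | 3,5-dimethoxy-4-(methoxymethoxy)benzaldehyde | COCOc1c(OC)cc(C=O)cc1OC | intermediate
3 | 3,5-dimethoxy-4-(methoxymethoxy)phenyl formate | COCOc1c(OC)cc(OC=O)cc1OC | intermediate (not isolated)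
4 | 3,5-dimethoxy-4-(methoxymethoxy)phenol | COCOc1c(OC)cc(O)cc1OC | intermediate
5 | 2-bromo-3,4,5-trimethoxybenzaldehyde | COc1cc(C=O)c(Br)c(OC)c1OC | starting material
6 | 2-[3,5-dimethoxy-4-(methoxymethoxy)phenoxy]-3,4,5-trimethoxybenzaldehyde | COCOc1c(OC)cc(Oc2c(C=O)cc(OC)c(OC)c2OC)cc1OC | intermediate
7 | 2-(4-hydroxy-3,5-dimethoxyphenoxy)-3,4,5-trimethoxybenzaldehyde | Oc1c(OC)cc(Oc2c(C=O)cc(OC)c(OC)c2OC)cc1OC | intermediate
8 | 2-fluoro-4,6-dimethoxybenzaldehyde | COc1cc(F)c(C=O)c(OC)c1 | starting material
9 | 2-[4-(2-formyl-3,5-dimethoxyphenoxy)-3,5-dimethoxyphenoxy]-3,4,5-trimethoxybenzaldehyde (C–D–E trimer dialdehyde) | O=Cc1cc(OC)c(OC)c(OC)c1Oc1cc(OC)c(Oc2cc(OC)cc(OC)c2C=O)c(OC)c1 | intermediate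
10 | C–D–E trimer bis(formate): 9 with both formyl groups replaced by formyloxy groups | O=COc1cc(OC)c(OC)c(OC)c1Oc1cc(OC)c(Oc2cc(OC)cc(OC)c2OC=O)c(OC)c1 | intermediate (not isolated)
11 | 2-[4-(2-hydroxy-3,5-dimethoxyphenoxy)-3,5-dimethoxyphenoxy]-3,4,5-trimethoxyphenol (C–D–E trimer diol) | Oc1cc(OC)c(OC)c(OC)c1Oc1cc(OC)c(Oc2cc(OC)cc(OC)c2O)c(OC)c1 | intermediate
12 | 4-fluoro-3,5-dimethoxybenzaldehyde | COc1cc(C=O)cc(OC)c1F | starting material
13 | 4-fluoro-2,6-dimethoxybenzaldehyde | COc1cc(F)cc(OC)c1C=O | starting material
14 | B–C–D–E tetramer aldehyde phenol: 11 with a 4-formyl-2,6-dimethoxyphenyl group on the ring C oxygen, ring E hydroxyl free | O=Cc1cc(OC)c(Oc2cc(OC)c(OC)c(OC)c2Oc2cc(OC)c(Oc3cc(OC)cc(OC)c3O)c(OC)c2)c(OC)c1 | intermediate (not isolated)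
15 | B–C–D–E–F pentamer dialdehyde: 14 with a 4-formyl-3,5-dimethoxyphenyl group on the ring E oxygen | O=Cc1cc(OC)c(Oc2cc(OC)c(OC)c(OC)c2Oc2cc(OC)c(Oc3cc(OC)cc(OC)c3Oc3cc(OC)c(C=O)c(OC)c3)c(OC)c2)c(OC)c1 | intermediate
16 | pentamer bis(formate): 15 with both formyl groups replaced by formyloxy groups | O=COc1cc(OC)c(Oc2cc(OC)c(OC)c(OC)c2Oc2cc(OC)c(Oc3cc(OC)cc(OC)c3Oc3cc(OC)c(OC=O)c(OC)c3)c(OC)c2)c(OC)c1 | intermediate (not isolated)
17 | B–C–D–E–F pentamer diol: ring B 4-hydroxy-2,6-dimethoxyphenoxy and ring F 4-hydroxy-3,5-dimethoxyphenoxy, eleven methyl ethers | Oc1cc(OC)c(Oc2cc(OC)c(OC)c(OC)c2Oc2cc(OC)c(Oc3cc(OC)cc(OC)c3Oc3cc(OC)c(O)c(OC)c3)c(OC)c2)c(OC)c1 | intermediate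
18 | A–F hexamer aldehyde phenol: 17 with a 4-formyl-2,6-dimethoxyphenyl group on the ring B oxygen, ring F hydroxyl free | O=Cc1cc(OC)c(Oc2cc(OC)c(Oc3cc(OC)c(OC)c(OC)c3Oc3cc(OC)c(Oc4cc(OC)cc(OC)c4Oc4cc(OC)c(O)c(OC)c4)c(OC)c3)c(OC)c2)c(OC)c1 | intermediate (not isolated)
19 | A–G heptamer dialdehyde: 18 with a 4-formyl-3,5-dimethoxyphenyl group on the ring F oxygen | O=Cc1cc(OC)c(Oc2cc(OC)c(Oc3cc(OC)c(OC)c(OC)c3Oc3cc(OC)c(Oc4cc(OC)cc(OC)c4Oc4cc(OC)c(Oc5cc(OC)c(C=O)c(OC)c5)c(OC)c4)c(OC)c3)c(OC)c2)c(OC)c1 | intermediate
20 | heptamer bis(formate): 19 with both formyl groups replaced by formyloxy groups | O=COc1cc(OC)c(Oc2cc(OC)c(Oc3cc(OC)c(OC)c(OC)c3Oc3cc(OC)c(Oc4cc(OC)cc(OC)c4Oc4cc(OC)c(Oc5cc(OC)c(OC=O)c(OC)c5)c(OC)c4)c(OC)c3)c(OC)c2)c(OC)c1 | intermediate (not isolated)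
21 | A–G heptamer diol: pentadeca-O-methyl ether of 22 with free hydroxyls at C4 of ring A and C4 of ring G | Oc1cc(OC)c(Oc2cc(OC)c(Oc3cc(OC)c(OC)c(OC)c3Oc3cc(OC)c(Oc4cc(OC)cc(OC)c4Oc4cc(OC)c(Oc5cc(OC)c(O)c(OC)c5)c(OC)c4)c(OC)c3)c(OC)c2)c(OC)c1 | intermediate
22 | CNP0351377.0, heptamer A–G with seventeen free hydroxyls (no stereocentre) | Oc1cc(O)c(Oc2cc(O)c(Oc3cc(O)c(O)c(O)c3Oc3cc(O)c(Oc4cc(O)cc(O)c4Oc4cc(O)c(Oc5cc(O)c(O)c(O)c5)c(O)c4)c(O)c3)c(O)c2)c(O)c1 | target

## Step count and risks

Total: 11 steps. Longest linear sequence: 11 steps (1 to 22); the four coupling partners 5, 8, 12 and 13 are purchased.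

**Step 9 (key step).** The most likely failure is incomplete sorting of the two phenols. Fluoride 12 is an electron-rich, doubly flanked electrophile, so stage one may stall and leave ring B phenoxide that later takes up 13; or, at the temperature needed, the ring F phenoxide may begin to attack 12. Either process gives isomeric heptamers.
Fallback: it sets out from 17. Stage one is run alone with 12, and the hexamer aldehyde phenol 18 is isolated and freed from isomers by chromatography. Ring G is then joined in a form that needs no later oxidation. Copper-catalysed Ullmann coupling of 18 with 5-iodo-1,2,3-trimethoxybenzene (CuI, picolinic acid, K3PO4, DMSO) should give the heptamer monoaldehyde with a 3,4,5-trimethoxyphenyl ring G F1. Baeyer–Villiger oxidation of its one formyl group gives the heptamer monoformate F2, and methanolysis the heptamer monophenol F3. BBr3 cleavage of its sixteen methyl ethers comes back to the route at 22.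

**Step 7.** The same sorting is less clear-cut here, because the ring C phenoxide itself has an ortho aryloxy group. A slow first stage would let the ring E phenoxide or, later, fluoride 13 intervene at the wrong site.
Fallback: it sets out from 11. Only 12 is added, and tetramer 14 is isolated and purified. Ring F is then attached to the crowded ring E phenol by copper-catalysed Ullmann coupling with 4-bromo-2,6-dimethoxybenzaldehyde instead of SNAr, which comes back at 15. No compound outside the list is made (F0).

**Step 5.** Substitution may be sluggish, because the formyl group of 8 is weakened as an acceptor by its ortho and para methoxy donors, and prolonged heating exposes the electron-rich phenoxide of 7 to oxidative decomposition.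
Fallback: it sets out from 7. Copper-catalysed Ullmann coupling with 2-bromo-4,6-dimethoxybenzaldehyde, whose ortho-formyl group helps as in step 3, comes back directly at 9. No new compound is made (F0).

**Step 3.** Reductive loss of bromine or base-induced disproportionation of the aldehyde may outrun C–O coupling at the doubly ortho-substituted bromide.
Fallback: it sets out from 4. Classical Ullmann coupling with methyl 2-bromo-3,4,5-trimethoxybenzoate (CuO, K2CO3, pyridine, reflux) should give the diaryl ether ester F4. LiAlH4 reduction gives the benzylic alcohol F5, and MnO2 oxidation comes back at 6.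

**Step 11.** Methyl ethers flanked by aryloxy groups may be cleaved incompletely, and the polyphenol may oxidise in air during isolation.
Fallback: it sets out from 21. After the BBr3 treatment the crude polyphenol is not isolated but acetylated (Ac2O, pyridine) to the heptadecaacetate F6. This is purified on silica, where partly methylated material separates and can be resubmitted to BBr3. Acid methanolysis (HCl in MeOH, Ar) comes back at 22.

## Further compounds

F1 | step 9 | heptamer monoaldehyde: 18 with a 3,4,5-trimethoxyphenyl group on the ring F oxygen | O=Cc1cc(OC)c(Oc2cc(OC)c(Oc3cc(OC)c(OC)c(OC)c3Oc3cc(OC)c(Oc4cc(OC)cc(OC)c4Oc4cc(OC)c(Oc5cc(OC)c(OC)c(OC)c5)c(OC)c4)c(OC)c3)c(OC)c2)c(OC)c1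
F2 | step 9 | heptamer monoformate: F1 with the formyl group replaced by a formyloxy group | O=COc1cc(OC)c(Oc2cc(OC)c(Oc3cc(OC)c(OC)c(OC)c3Oc3cc(OC)c(Oc4cc(OC)cc(OC)c4Oc4cc(OC)c(Oc5cc(OC)c(OC)c(OC)c5)c(OC)c4)c(OC)c3)c(OC)c2)c(OC)c1
F3 | step 9 | heptamer monophenol: hexadeca-O-methyl ether of 22 with the ring A C4 hydroxyl free | Oc1cc(OC)c(Oc2cc(OC)c(Oc3cc(OC)c(OC)c(OC)c3Oc3cc(OC)c(Oc4cc(OC)cc(OC)c4Oc4cc(OC)c(Oc5cc(OC)c(OC)c(OC)c5)c(OC)c4)c(OC)c3)c(OC)c2)c(OC)c1
F0 | step 7 | none | none
F0 | step 5 | none | none
F4 | step 3 | methyl 2-[3,5-dimethoxy-4-(methoxymethoxy)phenoxy]-3,4,5-trimethoxybenzoate | COC(=O)c1cc(OC)c(OC)c(OC)c1Oc1cc(OC)c(OCOC)c(OC)c1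
F5 | step 3 | {2-[3,5-dimethoxy-4-(methoxymethoxy)phenoxy]-3,4,5-trimethoxyphenyl}methanol | OCc1cc(OC)c(OC)c(OC)c1Oc1cc(OC)c(OCOC)c(OC)c1
F6 | step 11 | heptadecaacetate of 22 | CC(=O)Oc1cc(OC(C)=O)c(Oc2cc(OC(C)=O)c(Oc3cc(OC(C)=O)c(OC(C)=O)c(OC(C)=O)c3Oc3cc(OC(C)=O)c(Oc4cc(OC(C)=O)cc(OC(C)=O)c4Oc4cc(OC(C)=O)c(Oc5cc(OC(C)=O)c(OC(C)=O)c(OC(C)=O)c5)c(OC(C)=O)c4)c(OC(C)=O)c3)c(OC(C)=O)c2)c(OC(C)=O)c1
A1 | alternative 1 | dimethyl 5-[4-(benzyloxy)-3,5-dimethoxyphenoxy]-2,4,6-trihydroxyisophthalate | COC(=O)c1c(O)c(Oc2cc(OC)c(OCc3ccccc3)c(OC)c2)c(O)c(C(=O)OC)c1O
A2 | alternative 1 | dimethyl 2-[4-(benzyloxy)-3,5-dimethoxyphenoxy]malonate | COC(=O)C(Oc1cc(OC)c(OCc2ccccc2)c(OC)c1)C(=O)OC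
A3 | alternative 1 | dimethyl 3-oxopentanedioate | COC(=O)CC(=O)CC(=O)OC
A4 | alternative 2 | A–B–C trimer hydroquinone, 5-aryloxy-2,3-dimethoxybenzene-1,4-diol with aryl = 3,5-dimethoxy-4-... ring B bearing the 2,4,6-trimethoxyphenyl ring A on its open oxygen | COc1cc(OC)c(Oc2cc(OC)c(Oc3cc(O)c(OC)c(OC)c3O)c(OC)c2)c(OC)c1
A5 | alternative 2 | racemic 4-hydroxy-2,3-dimethoxy-4-{1-[2,6-dimethoxy-4-(2,4,6-trimethoxyphenoxy)phenoxy]vinyl}cyclobut-2-en-1-one | COC1=C(OC)C(O)(C(=C)Oc2c(OC)cc(Oc3c(OC)cc(OC)cc3OC)cc2OC)C1=O
A6 | alternative 2 | dimethyl squarate (3,4-dimethoxycyclobut-3-ene-1,2-dione) | COC1=C(OC)C(=O)C1=O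
A7 | alternative 3 | 5-[4-(benzyloxy)-2,6-dimethoxyphenoxy]-3-ethoxy-2-methoxyphenol | CCOc1cc(Oc2c(OC)cc(OCc3ccccc3)cc2OC)cc(O)c1OC
A8 | alternative 3 | 5-(benzyloxy)-2-(ethynyloxy)-1,3-dimethoxybenzene | C#COc1c(OC)cc(OCc2ccccc2)cc1OC
A9 | alternative 3 | racemic 3-ethoxy-4-methoxycyclobut-2-en-1-one | CCOC1=CC(=O)C1OC
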